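The C1–C8 bond is the disconnection on which everything rests. The C6–C7(prenyl)–C8 bridge is a lavandulyl unit, and ring A (C1–C2–C3–C4–C5–C9) without its C1 acyl and C3 alkyl groups has a mirror plane through C2 and C5. The precursor is therefore a 3,5-dimethoxycyclohexa-2,5-dienone whose quaternary carbon (future C5) carries prenyl and an (S)-lavandulol-derived lavandulyl arm. Cobalt-hydride hydrogen-atom transfer to the isopropenyl group and oxidation give a C8 cation equivalent; one diastereotopic methoxy-enone alpha carbon captures it, closing ring B, forming C1–C8, unveiling the C9 ketone and setting C1 and C5 from C7 in one operation.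

Key step: step 6

Numbering used: C1 acyl-bearing bridgehead; C2(=O)–C3–C4(OH) enolised diketone bridge with the hydroxyalkyl chain on C3; C5 prenyl-bearing bridgehead; C6 methylene; C7 prenyl-bearing methine; C8 gem-dimethyl carbon; C9 bridging ketone. Ring A is C1–C2–C3–C4–C5–C9 and ring B is C1–C8–C7–C6–C5–C9.

Assumption: the lipase acetylates (R)-lavandulol faster, so the unreacted alcohol is the S enantiomer.

Remark: the lavandulyl stereocentre keeps its geometry throughout. Its descriptor is S in 2 and 3 and R from 6 onwards (C7 of the bicycle) only because substituent priorities change. The C1 descriptor likewise switches with the C1 and C3 substituents without any change in geometry.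

**Route**

Step 1
Reactants: 1 (±)-lavandulol
Product: 2 (S)-lavandulol
Conditions: immobilised Candida antarctica lipase B, vinyl acetate, hexane, rt, stopped beyond half conversion; chromatography
Reagents that add atoms: none
Why: Enzymatic kinetic resolution by lipase-catalysed transesterification, in which the enzyme is expected to acetylate the R enantiomer faster, so that running past half conversion should leave the slower S alcohol in high enantiomeric purity (no stereocentre is formed; the future C7 centre is selected here).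

Step 2
Reactants: 2 (S)-lavandulol
Product: 3 (S)-lavandulyl iodide
Conditions: PPh3, I2, imidazole, CH2Cl2, 0 °C → rt
Reagents that add atoms: iodine, I-I
Why: Appel-type iodination (SN2 displacement of the alkoxyphosphonium ion at the primary carbon), which touches neither the adjacent stereocentre nor the alkenes.

Step 3
Reactants: 4 1,5-dimethoxycyclohexa-1,4-diene; 3 (S)-lavandulyl iodide
Product: 6 1,5-dimethoxy-6-[(2R)-5-methyl-2-(prop-1-en-2-yl)hex-4-en-1-yl]cyclohexa-1,4-diene, via lithiated diene 5 (not isolated)
Conditions: 4 (slight excess over base), t-BuLi, THF, −78 °C; then 3, −78 °C → rt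
Reagents that add atoms: (S)-lavandulyl iodide (3), IC[C@@H](CC=C(C)C)C(C)=C
Why: Deprotonation of the methylene flanked by both methoxy-bearing carbons gives a pentadienyl anion that undergoes SN2 alkylation at its central carbon; the beta-branched iodide is introduced first, onto the less hindered anion, to keep E2 elimination down, and no new stereocentre arises.

Step 4
Reactants: 6 1,5-dimethoxy-6-[(2R)-5-methyl-2-(prop-1-en-2-yl)hex-4-en-1-yl]cyclohexa-1,4-diene; 7 prenyl bromide
Product: 9 1,5-dimethoxy-6-(3-methylbut-2-en-1-yl)-6-[(2R)-5-methyl-2-(prop-1-en-2-yl)hex-4-en-1-yl]cyclohexa-1,4-diene, via lithiated dialkyl precursor 8 (not isolated)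
Conditions: t-BuLi, THF, −78 °C; then 7, −78 → 0 °C
Reagents that add atoms: prenyl bromide (7), CC(C)=CCBr
Why: A second lithiation at the same, now tertiary, doubly allylic carbon and SN2 allylation with the reactive primary allylic bromide build the quaternary carbon, which is not stereogenic because the two ring arms are identical.

Step 5
Reactants: 9 1,5-dimethoxy-6-(3-methylbut-2-en-1-yl)-6-[(2R)-5-methyl-2-(prop-1-en-2-yl)hex-4-en-1-yl]cyclohexa-1,4-diene
Product: 10 3,5-dimethoxy-4-(3-methylbut-2-en-1-yl)-4-[(2R)-5-methyl-2-(prop-1-en-2-yl)hex-4-en-1-yl]cyclohexa-2,5-dien-1-one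
Conditions: t-BuOOH (in decane), pyridinium dichromate (C5H5NH)2Cr2O7 (20 mol %), Celite, PhH, 10 °C → rt
Reagents that add atoms: tert-butyl hydroperoxide, CC(C)(C)OO
Why: Bis-allylic oxidation of a Birch-type 1,4-diene by a chromium-promoted tert-butylperoxyl radical chain, in which the ring CH2 flanked by two enol ether double bonds has by far the weakest C–H bond and the peroxide formed there collapses to the cross-conjugated dienone, the ring staying symmetric.

Step 6
Reactants: 10 3,5-dimethoxy-4-(3-methylbut-2-en-1-yl)-4-[(2R)-5-methyl-2-(prop-1-en-2-yl)hex-4-en-1-yl]cyclohexa-2,5-dien-1-one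
Product: 12 (1R,5S,7R)-4-methoxy-8,8-dimethyl-5,7-bis(3-methylbut-2-en-1-yl)bicyclo[3.3.1]non-3-ene-2,9-dione (C7 prenyl exo), via C9 methyloxocarbenium ion 11 (not isolated)
Conditions: N,N'-bis(3,5-di-tert-butylsalicylidene)-1,2-cyclohexanediaminocobalt C36H52CoN2O2 (racemic, divalent cobalt, 5 mol %), N-fluoro-2,4,6-trimethylpyridinium triflate, (Me2SiH)2O, PhCF3, 0 °C → rt, 0.02 M, argon
Reagents that add atoms: none
Why: Proposed new method: the cobalt hydride generated from the fluorocobalt species and the silane should transfer a hydrogen atom to the CH2 terminus of the isopropenyl group, the tertiary C8 radical is oxidised through an alkylcobalt to a C8 cation equivalent, the alpha carbon of one methoxy-enone arm (C1) attacks it to form C1–C8, and the resulting C9 methyloxocarbenium ion 11 is demethylated by the released collidine to the bridging ketone. The closest known reaction types are Mukaiyama-type Markovnikov hydrofunctionalisations of 1,1-disubstituted alkenes under the same cobalt-salen, N-fluoropyridinium and silane conditions (radical-polar crossover) and Lewis-acid ring closures of 6,6-dialkyl-1,5-dimethoxycyclohexa-1,4-dienes onto tertiary cation precursors; capture of the cobalt-generated cation by the carbon of a vinylogous ester is the untested part. Ring B closes in a six-membered enolendo mode (endo with respect to the C1=C9 enol ether bond) through a chair in which C6, C7 and C8 arch over one face of the flat dienone. C1 and C5 become stereogenic in the same event and are both set by C7: only attack by the arm that lets the C7 prenyl group sit equatorial (exo, away from the remaining half of ring A) avoids a syn-axial clash, and the cis relation of the two bridgeheads is imposed by the bicycle. The step needs site-selective hydrogen-atom transfer (the 1,1-disubstituted alkene is more accessible to the bulky cobalt hydride than the trisubstituted prenyl groups), carbon over oxygen capture (attack by a methoxy oxygen gives a tert-alkyl oxonium ion that reverts, whereas the carbon adduct is demethylated irreversibly) and preference for C1 over the C5 prenyl alkene (the ring-bound enol ether is held in place and is the better nucleophile). The dienone oxidation level is what lets the enol ethers survive the electrophilic fluorine oxidant, and the oxidative, acid-free conditions steer the C8 intermediate to C1 rather than to reductive radical addition at the methoxy-bearing beta carbon.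

Step 7
Reactants: 12 (1R,5S,7R)-4-methoxy-8,8-dimethyl-5,7-bis(3-methylbut-2-en-1-yl)bicyclo[3.3.1]non-3-ene-2,9-dione
Product: 14 (1S,5S,7R)-3-iodo-4-methoxy-8,8-dimethyl-5,7-bis(3-methylbut-2-en-1-yl)bicyclo[3.3.1]non-3-ene-2,9-dione, via C3-lithio enone 13 (not isolated)
Conditions: lithium 2,2,6,6-tetramethylpiperidide (LiTMP, 1.05 equiv), THF, −78 °C, short metalation; then I2, −78 °C
Reagents that add atoms: iodine, I-I
Why: Kinetic deprotonation of the vinylic C3–H (alpha to the C2 carbonyl, next to the coordinating C4 methoxy group and far less hindered than the C1–H beside the C8 quaternary carbon) by the bulky amide, followed by iodinolysis of the vinyllithium, with no stereocentre affected.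

Step 8
Reactants: 15 2-methylbut-3-en-2-ol
Product: 16 triethyl[(2-methylbut-3-en-2-yl)oxy]silane
Conditions: Et3SiOTf, 2,6-lutidine, CH2Cl2, 0 °C
Reagents that add atoms: triethylsilyl trifluoromethanesulfonate, CC[Si](CC)(CC)OS(=O)(=O)C(F)(F)F
Why: Silylation of a tertiary alcohol with a silyl triflate and a hindered pyridine base, giving an ether that survives organolithium and palladium chemistry and is cleaved by fluoride.

Step 9
Reactants: 16 triethyl[(2-methylbut-3-en-2-yl)oxy]silane; 14 (1S,5S,7R)-3-iodo-4-methoxy-8,8-dimethyl-5,7-bis(3-methylbut-2-en-1-yl)bicyclo[3.3.1]non-3-ene-2,9-dione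
Product: 18 (1R,5S,7R)-4-methoxy-8,8-dimethyl-5,7-bis(3-methylbut-2-en-1-yl)-3-[3-methyl-3-(triethylsilyloxy)butyl]bicyclo[3.3.1]non-3-ene-2,9-dione, via B-alkyl-9-BBN 17 (not isolated)
Conditions: 16, 9-BBN dimer, THF, 0 °C → rt; then 14, PdCl2(dppf) (5 mol %), AsPh3, Cs2CO3, DMF/H2O, rt
Reagents that add atoms: triethyl[(2-methylbut-3-en-2-yl)oxy]silane (16), CC[Si](CC)(CC)OC(C)(C)C=C
Why: Anti-Markovnikov hydroboration of the terminal alkene with 9-BBN followed by B-alkyl Suzuki–Miyaura coupling with the alpha-iodo enone, a class of vinyl iodide that undergoes oxidative addition readily, the borane being consumed before 14 and its prenyl groups are introduced.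

Step 10
Reactants: 19 (R)-2-methylbutanoic acid
Product: 20 (R)-2-methylbutanoyl chloride
Conditions: (COCl)2, DMF (cat.), CH2Cl2, 0 °C → rt; volatiles removed cold, used crude
Reagents that add atoms: oxalyl chloride, O=C(Cl)C(=O)Cl
Why: Acid chloride formation through the Vilsmeier-type chloroiminium catalyst under base-free conditions, which do not enolise the alpha stereocentre.

Step 11
Reactants: 18 (1R,5S,7R)-4-methoxy-8,8-dimethyl-5,7-bis(3-methylbut-2-en-1-yl)-3-[3-methyl-3-(triethylsilyloxy)butyl]bicyclo[3.3.1]non-3-ene-2,9-dione; 20 (R)-2-methylbutanoyl chloride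
Product: 22 (1S,5S,7R)-4-methoxy-8,8-dimethyl-1-[(2R)-2-methylbutanoyl]-5,7-bis(3-methylbut-2-en-1-yl)-3-[3-methyl-3-(triethylsilyloxy)butyl]bicyclo[3.3.1]non-3-ene-2,9-dione, via C1-lithio bridgehead species 21 (not isolated)
Conditions: LiTMP, THF, −78 °C; then cannulated into 20 (excess) in THF, −78 °C
Reagents that add atoms: (R)-2-methylbutanoyl chloride (20), CC[C@@H](C)C(=O)Cl
Why: Bridgehead lithiation at C1 (the only acidic C–H left, activated by the C2 and C9 carbonyls) and C-acylation with the acid chloride, the bridgehead anion reacting on carbon with retention because it cannot planarise, while inverse addition at low temperature is meant to suppress ketene formation and so keep the R centre of the acyl group that comes from 19.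

Step 12
Reactants: 22 (1S,5S,7R)-4-methoxy-8,8-dimethyl-1-[(2R)-2-methylbutanoyl]-5,7-bis(3-methylbut-2-en-1-yl)-3-[3-methyl-3-(triethylsilyloxy)butyl]bicyclo[3.3.1]non-3-ene-2,9-dione
Product: 24 (1S,5S,7R)-4-hydroxy-3-(3-hydroxy-3-methylbutyl)-8,8-dimethyl-1-[(2R)-2-methylbutanoyl]-5,7-bis(3-methylbut-2-en-1-yl)bicyclo[3.3.1]non-3-ene-2,9-dione (target CNP0326306.1), via lithium enolate 23 (not isolated)
Conditions: LiCl, DMSO, 120 °C; cooled to rt, Bu4NF (THF solution); cold dilute HCl to pH 4–5
Reagents that add atoms: none
Why: SN2 O-demethylation of the vinylogous methyl ester by chloride (Krapcho-type conditions) gives the stabilised diketonate, in which the silyl ether is then cleaved by fluoride without risk of the freed alkoxide adding to C4, and the mildly acidic work-up should return the enol and the tertiary alcohol without cyclodehydration.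

**Compound list**

1 | (±)-lavandulol, (RS)-5-methyl-2-(prop-1-en-2-yl)hex-4-en-1-ol | CC(C)=CCC(CO)C(C)=C | starting material
2 | (S)-lavandulol | OC[C@@H](CC=C(C)C)C(C)=C | intermediate
3 | (S)-lavandulyl iodide, (5S)-6-iodo-2-methyl-5-(prop-1-en-2-yl)hex-2-ene | IC[C@@H](CC=C(C)C)C(C)=C | intermediate
4 | 1,5-dimethoxycyclohexa-1,4-diene | COC1=CCC=C(OC)C1 | starting material
5 | 6-lithio-1,5-dimethoxycyclohexa-1,4-diene (pentadienyl anion, drawn C-lithiated) | COC1=CCC=C(OC)C1[Li] | intermediate
6 | 1,5-dimethoxy-6-[(2R)-5-methyl-2-(prop-1-en-2-yl)hex-4-en-1-yl]cyclohexa-1,4-diene | COC1=CCC=C(OC)C1C[C@@H](CC=C(C)C)C(C)=C | intermediate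
7 | prenyl bromide, 1-bromo-3-methylbut-2-ene | CC(C)=CCBr | starting material
8 | 6-lithio derivative of 6 | COC1=CCC=C(OC)C1([Li])C[C@@H](CC=C(C)C)C(C)=C | intermediate
9 | 1,5-dimethoxy-6-(3-methylbut-2-en-1-yl)-6-[(2R)-5-methyl-2-(prop-1-en-2-yl)hex-4-en-1-yl]cyclohexa-1,4-diene | COC1=CCC=C(OC)C1(CC=C(C)C)C[C@@H](CC=C(C)C)C(C)=C | intermediate
10 | 3,5-dimethoxy-4-(3-methylbut-2-en-1-yl)-4-[(2R)-5-methyl-2-(prop-1-en-2-yl)hex-4-en-1-yl]cyclohexa-2,5-dien-1-one (key-step precursor) | COC1=CC(=O)C=C(OC)C1(CC=C(C)C)C[C@@H](CC=C(C)C)C(C)=C | intermediate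
11 | C9 O-methyl oxocarbenium ion of the ring-closed bicycle | [C@H]12C(=O)C=C(OC)[C@](CC=C(C)C)(C[C@@H](CC=C(C)C)C1(C)C)C2=[O+]C | intermediate
12 | (1R,5S,7R)-4-methoxy-8,8-dimethyl-5,7-bis(3-methylbut-2-en-1-yl)bicyclo[3.3.1]non-3-ene-2,9-dione, C7 prenyl exo (key-step product) | [C@H]12C(=O)C=C(OC)[C@](CC=C(C)C)(C[C@@H](CC=C(C)C)C1(C)C)C2=O | intermediate
13 | C3-lithio derivative of 12 | [C@H]12C(=O)C([Li])=C(OC)[C@](CC=C(C)C)(C[C@@H](CC=C(C)C)C1(C)C)C2=O | intermediate
14 | (1S,5S,7R)-3-iodo-4-methoxy-8,8-dimethyl-5,7-bis(3-methylbut-2-en-1-yl)bicyclo[3.3.1]non-3-ene-2,9-dione | [C@H]12C(=O)C(=C(OC)[C@](CC=C(C)C)(C[C@@H](CC=C(C)C)C1(C)C)C2=O)I | intermediate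
15 | 2-methylbut-3-en-2-ol | CC(C)(O)C=C | starting material
16 | triethyl[(2-methylbut-3-en-2-yl)oxy]silane | CC[Si](CC)(CC)OC(C)(C)C=C | intermediate
17 | 9-[3-methyl-3-(triethylsilyloxy)butyl]-9-borabicyclo[3.3.1]nonane | CC[Si](CC)(CC)OC(C)(C)CCB1C2CCCC1CCC2 | intermediate
18 | (1R,5S,7R)-4-methoxy-8,8-dimethyl-5,7-bis(3-methylbut-2-en-1-yl)-3-[3-methyl-3-(triethylsilyloxy)butyl]bicyclo[3.3.1]non-3-ene-2,9-dione | [C@H]12C(=O)C(CCC(C)(C)O[Si](CC)(CC)CC)=C(OC)[C@](CC=C(C)C)(C[C@@H](CC=C(C)C)C1(C)C)C2=O | intermediate
19 | (R)-2-methylbutanoic acid | CC[C@@H](C)C(=O)O | starting material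
20 | (R)-2-methylbutanoyl chloride | CC[C@@H](C)C(=O)Cl | intermediate
21 | C1-lithio (bridgehead) derivative of 18 | [Li][C@]12C(=O)C(CCC(C)(C)O[Si](CC)(CC)CC)=C(OC)[C@](CC=C(C)C)(C[C@@H](CC=C(C)C)C1(C)C)C2=O | intermediate
22 | (1S,5S,7R)-4-methoxy-8,8-dimethyl-1-[(2R)-2-methylbutanoyl]-5,7-bis(3-methylbut-2-en-1-yl)-3-[3-methyl-3-(triethylsilyloxy)butyl]bicyclo[3.3.1]non-3-ene-2,9-dione | CC[C@@H](C)C(=O)[C@]12C(=O)C(CCC(C)(C)O[Si](CC)(CC)CC)=C(OC)[C@](CC=C(C)C)(C[C@@H](CC=C(C)C)C1(C)C)C2=O | intermediate
23 | lithium C4-enolate of the O-demethylated silyl ether | CC[C@@H](C)C(=O)[C@]12C(=O)C(CCC(C)(C)O[Si](CC)(CC)CC)=C(O[Li])[C@](CC=C(C)C)(C[C@@H](CC=C(C)C)C1(C)C)C2=O | intermediate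
24 | (1S,5S,7R)-4-hydroxy-3-(3-hydroxy-3-methylbutyl)-8,8-dimethyl-1-[(2R)-2-methylbutanoyl]-5,7-bis(3-methylbut-2-en-1-yl)bicyclo[3.3.1]non-3-ene-2,9-dione | CC[C@@H](C)C(=O)[C@]12C(=O)C(CCC(C)(C)O)=C(O)[C@](CC=C(C)C)(C[C@@H](CC=C(C)C)C1(C)C)C2=O | target

Total step count: 12. Longest linear sequence: 10 steps (1, 2, 3, 4, 5, 6, 7, 9, 11, 12).

**Steps most likely to fail**

Step 6 (new method). Hydrogen-atom transfer may not discriminate well enough between the isopropenyl and prenyl alkenes. Reversible hydrogen-atom transfer may move the terminal double bond into the C7–C8 position and erase the C7 centre. The C8 intermediate may be intercepted by a methoxy oxygen, by the C5 prenyl alkene or by the wrong arm instead of by C1. The fallback uses known chemistry, sets out from 10 and returns at 12, and makes the cation in two classical stages instead of by radical-polar crossover. Mukaiyama hydration of 10 (Co(acac)2 cat., PhSiH3, O2, i-PrOH, rt) favours the 1,1-disubstituted alkene and traps the C8 radical with oxygen before it can cyclise or isomerise. It would give 4-[(2R)-2-(2-hydroxypropan-2-yl)-5-methylhex-4-en-1-yl]-3,5-dimethoxy-4-(3-methylbut-2-en-1-yl)cyclohexa-2,5-dien-1-one F1. Ionisation of this tertiary alcohol with BF3·OEt2 in CH2Cl2 at −78 °C is a Friedel–Crafts-type alkylation of the vinylogous ester carbon by a tertiary carbocation, as in Lewis-acid closures of dimethoxycyclohexadienes and biomimetic cation cyclisations of prenylated acylphloroglucinols. It should form the same C1–C8 bond under the same C7 control and, after loss of the C9 O-methyl group, deliver 12.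

Step 11. Metalation of the hindered C1–H beside the C8 quaternary carbon may be incomplete. Ketene formation from the acid chloride, or enolisation of the new ketone by excess base, would scramble the 2-methylbutanoyl stereocentre. The fallback sets out from 18 (through 21) and returns at 22, and replaces acyl substitution by carbonyl addition and oxidation. Reduction of 20 with LiAlH(O-t-Bu)3 in THF at −78 °C gives (R)-2-methylbutanal F2, used at once as a cold solution. Addition of 21 to it at −78 °C gives the carbinol (1S,5S,7R)-1-[(2R)-1-hydroxy-2-methylbutyl]-4-methoxy-8,8-dimethyl-5,7-bis(3-methylbut-2-en-1-yl)-3-[3-methyl-3-(triethylsilyloxy)butyl]bicyclo[3.3.1]non-3-ene-2,9-dione F3 as a mixture at the carbinol carbon, which does not matter. Its alkoxide cannot epimerise, and Dess–Martin periodinane oxidation under neutral conditions (CH2Cl2, NaHCO3, rt) gives 22.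

Step 7. Regiocontrol may be lost through direct C1 metalation, or through proton transfer from C1–H to the C3 anion before the iodine quench, leading to bridgehead iodination or mixtures. The fallback sets out from 12 and returns at 14, and traps the kinetic anion as it forms. LiTMP is added to 12 in the presence of Me3SiCl (in-situ quench, THF, −78 °C), which silylates 13 at once to give (1S,5S,7R)-4-methoxy-8,8-dimethyl-5,7-bis(3-methylbut-2-en-1-yl)-3-(trimethylsilyl)bicyclo[3.3.1]non-3-ene-2,9-dione F4. Ipso-iododesilylation with N-iodosuccinimide in MeCN at 0 °C then gives 14. The silicon-bearing C3 is the nucleophilic carbon of the vinylogous ester, and the beta-silyl oxocarbenium ion sheds silicon.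

**Further compounds**

F1 | step 6 | 4-[(2R)-2-(2-hydroxypropan-2-yl)-5-methylhex-4-en-1-yl]-3,5-dimethoxy-4-(3-methylbut-2-en-1-yl)cyclohexa-2,5-dien-1-one | COC1=CC(=O)C=C(OC)C1(CC=C(C)C)C[C@@H](CC=C(C)C)C(C)(C)O
F2 | step 11 | (R)-2-methylbutanal | CC[C@@H](C)C=O
F3 | step 11 | (1S,5S,7R)-1-[(2R)-1-hydroxy-2-methylbutyl]-4-methoxy-8,8-dimethyl-5,7-bis(3-methylbut-2-en-1-yl)-3-[3-methyl-3-(triethylsilyloxy)butyl]bicyclo[3.3.1]non-3-ene-2,9-dione (carbinol epimers) | CC[C@@H](C)C(O)[C@]12C(=O)C(CCC(C)(C)O[Si](CC)(CC)CC)=C(OC)[C@](CC=C(C)C)(C[C@@H](CC=C(C)C)C1(C)C)C2=O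
F4 | step 7 | (1S,5S,7R)-4-methoxy-8,8-dimethyl-5,7-bis(3-methylbut-2-en-1-yl)-3-(trimethylsilyl)bicyclo[3.3.1]non-3-ene-2,9-dione | [C@H]12C(=O)C([Si](C)(C)C)=C(OC)[C@](CC=C(C)C)(C[C@@H](CC=C(C)C)C1(C)C)C2=O
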